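Target in the alpha run climbs quickly and falls slowly. Its rise time r, the top reading 17.1 % over the opening rate, is 0.548 d, while it takes longer to halve afterwards, 1.89 d. This second time, read off two scattered readings, is the fall half-life h of target, an intermediate.

| flask | starting material | reagent in the second phase | remark | time | volume of the second phase over the first |
|---|---|---|---|---|---|
| alpha | 0.025 M | 0.0475 M | run made earlier |  |  |
| gamma | 0.038 M | 0.0475 M | run made earlier |  |  |
| epsilon | 0.050 M | 0.071 M | run made earlier |  |  |
| flask | 0.050 M | 0.0475 M |  | 2.5 d | 0.50 |

- alpha (time / d: target / %, starting material / %): 0.250: 7.8, 91.0; 0.500: 16.3, 78.7; 1.25: 17.1, 57.1; 3.00: 9.0, 42.0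
- gamma (time / d: target / %, starting material / %): 0.833: 17.3, 69.8; 1.67: 14.5, 58.7; 2.50: 11.4, 53.8; 3.00: 8.9, 53.0
- epsilon (time / d: target / %, starting material / %): 0.250: 10.9, 88.6; 0.500: 17.6, 73.3; 1.25: 16.2, 53.1; 3.00: 8.5, 42.9

(scatter of a reading: 0.5 percentage points)

- in the second phase: reagent in the second phase; everything else is in the first
- charges count per volume of the first phase; a concentration in a rate is the amount of a species over the volume of its own phase; every rate counts per litre of the first phase
- the earlier runs hold the two phases in the same ratio of volumes as the flask asked about

1. amount of target at 2.5 d, in percent of the starting material charged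
2. the change that raises the amount of target at 2.5 d, in percent of the starting material charged most ("none" if none brings more than 2 percentage points) (maple / larch / none)
3. amount of target at 2.5 d, in percent of the starting material charged, after larch

- maple: doubling the amount of reagent in the second phase, all else as stated
- larch: doubling the transfer coefficient of the reagent in the second phase, all else as stated

The ratio h/r is 3.45, and the flask is read at 2.5 d, later than r, so it is taken to stand on the falling side of its curve. Epsilon carries twice alpha's starting material and more reagent in the second phase. Its r shortens to 0.404 d, but its h of 1.88 d matches alpha's, and its top reading, 17.6 %, lies close to alpha's.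

My reckoning therefore carries alpha's 17.1 % at 1.25 d down the fall to 2.5 d and gives 10.8 % for the flask. Epsilon's target readings at 1.25 d and 3.00 d lie no higher than alpha's, though epsilon differs in both charges, so the reckoning expects no gain of 2 percentage points from maple or larch, and a slightly lower value after larch.

The forecast gives 11 %, none and 9 %: “Neither helps, so best is none”.

The flask gives 10.2 % and best none, with maple at −2.4 points and larch at −0.89 points, and 9.34 % after larch.

    reagent in the reaction phase ⇌ reagent in the second phase, rate k1*([reagent in the reaction phase] - [reagent in the second phase]/K1) per volume of the first phase (partition coefficient = 1.31, kL = 1.67 × 10⁻⁵ s⁻¹)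
    starting material + reagent in the reaction phase ⇌ target (K = 37.0 L mol⁻¹, k = 5.51 × 10⁻⁴ L mol⁻¹ s⁻¹)
    reagent in the reaction phase + target → over-reacted product (k = 0.00111 L mol⁻¹ s⁻¹)
    reagent in the reaction phase → decomposed reagent (k = 2.28 × 10⁻⁶ s⁻¹)

In the flask, target goes from 15.5 % at 1.25 d to 10.2 % at 2.50 d, a half-life over that stretch of 2.08 d, close to h. A neighbour of the flask, charged with 0.020 M of starting material, lies below alpha's charge, and alpha's top reading carried down the same h gives the estimate 10.8 % for it. That neighbour holds 10.4 % of target at 2.50 d, beside 49.3 % of over-reacted product.

The numbers in the tables are calculated for an exercise; noise was put on by code.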